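(The data stem from a simulated flask with constants of no real substance; the scatter is artificial.)

**The vessel.** The vessel is closed, stirred and isothermal. Substrate sits in the first phase, reagent in the second, and target forms in the first.

common to all: substrate 0.89 M

|  | reagent in the second phase | remark | time | volume of the second phase over the first |
|---|---|---|---|---|
| alder | 1.5 M | run made earlier |  |  |
| flask | 2.23 M |  | 3.0 min | 1.0 |

- alder (time / min: target / %): 0.417: 2.1; 0.833: 4.6; 1.33: 5.6; 1.50: 5.6; 2.00: 7.6; 2.50: 7.3; 3.00: 7.7

(scatter of a reading: 0.5 percentage points)

* amount of target at 3.0 min, in percent of the substrate charged
* the change that raises the amount of target at 3.0 min, in percent of the substrate charged most ("none" if none brings more than 2 percentage points) (beta / gamma / none)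
* amount of target at 3.0 min, in percent of the substrate charged, after beta

- in the second phase: reagent in the second phase; everything else is in the first
- charges count per volume of the first phase; a concentration in a rate is the amount of a species over the volume of its own phase; every rate counts per litre of the first phase
- the earlier runs hold the two phases in the same ratio of volumes as the flask asked about

**Both ends.** At the early end, the alder run gains target steadily. At the late end it has stopped climbing: from 2.00 min to 3.00 min the reading moves by 0.1 percentage points, against a scatter of 0.5 points. Those last readings average 7.53 %, which leaves 92.5 % of the substrate if target is the sole product, and the run reads as a reversible step at its plateau. Counting target as the sole product, the alder run gives 0.0543 M⁻¹. This is the plateau quotient, c target over c substrate left and over c reagent charged, an apparent equilibrium constant.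

**Reagent charge.** At 2.23 M the quotient puts target over substrate at 0.121, so my reckoning for the flask is 10.8 %. Doubling the charge gives 19.5 %, a gain of 8.7 points against the margin of 2 points.

**Transfer coefficient.** In this reckoning, doubling it changes the pace of crossing, not the quotient, and the alder readings stand level from 2.00 min. My reckoning therefore keeps 10.8 % after beta and names gamma as best.

**The result.** The forecast gave 10.7 %, gamma as best and 11.3 % after beta, holding that “Doubling the transfer coefficient only speeds the approach”. The flask gives 9.86 %, and gamma is best: it adds 4.6 points, against the reckoned 8.7 points, while beta adds 0.031 points, reaching 9.89 %.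

    reagent in the reaction phase ⇌ reagent in the second phase, rate k1*([reagent in the reaction phase] - [reagent in the second phase]/K1) per volume of the first phase (partition coefficient = 2.60, kL = 0.0500 s⁻¹)
    substrate + reagent in the reaction phase ⇌ target (K = 0.240 M⁻¹, k = 0.00460 M⁻¹ s⁻¹)
    reagent in the reaction phase + target → over-reacted product (k = 0.00360 M⁻¹ s⁻¹)
    reagent in the reaction phase + target → over-reaction product (k = 0.00260 M⁻¹ s⁻¹)

**Substrate charge.** At 3.00 min the flask holds 9.86 % target and 85.5 % substrate, a quotient of 0.0517 M⁻¹ beside the 0.0543 M⁻¹ read from alder. The neighbour flask, charged with 2.2 M of substrate, is reckoned by the same quotient at 10.8 % and gives 9.12 %, with 87 % substrate left, so its quotient is 0.0471 M⁻¹. Reagent in the reaction phase stands at 0.502 M in the neighbour flask and 0.566 M in the flask. Taken on that concentration, the quotient is 0.209 M⁻¹ in the neighbour flask and 0.204 M⁻¹ in the flask.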